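**Strategy.** Everything rests on cutting the side-chain bond C1'–C2', between the carbinol carbon on coumarin C8 and the carbon that carries the flavone O7 aryl ether and the isopropenyl group. The key step exploits the fact that the C1' hydroxyl is homoallylic to the C3'(CH3)=C4'H2 alkene and anti to the C2' aryloxy group: a chiral-phosphoric-acid-catalysed allylboration of 7-methoxy-8-formylcoumarin with an (E)-γ-aryloxy-β-methylallyl pinacol boronate built on O7 of the flavone A ring. The oxygen-bearing carbon reacts as a nucleophile (polarity reversal), and one operation gives the C–C bond, both stereocentres and the isopropenyl group, as the last step.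

Key step: step 11

Assumption: the flavone half (5,7-dihydroxy-3,6,8,4'-tetramethoxyflavone) is treated as not purchasable and is made from commercial nevadensin. Locants 1' and 2' denote the carbinol carbon and the aryloxy-bearing carbon of the side chain; the target is (1'R,2'S), i.e. the anti diol monoether.

**Route**

Step 1
Reactants: 1 umbelliferone (7-hydroxycoumarin)
Product: 2 7-hydroxy-2-oxo-2H-chromene-8-carbaldehyde
Conditions: hexamethylenetetramine, TFA, 90 °C; then aq. HCl, 60 °C
Reagents that add atoms: hexamethylenetetramine C1N2CN3CN1CN(C2)C3; water O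
Why: Duff formylation; the phenol directs the iminium electrophile to C8, the position between the OH and the ring oxygen, and hydrolysis of the benzyliminium should release the aldehyde.

Step 2
Reactants: 2 7-hydroxy-2-oxo-2H-chromene-8-carbaldehyde
Product: 3 7-methoxy-2-oxo-2H-chromene-8-carbaldehyde
Conditions: MeI, K2CO3, DMF, rt
Reagents that add atoms: iodomethane CI
Why: Williamson O-methylation of the only acidic OH; the aldehyde and the lactone are untouched by carbonate at room temperature.

Step 3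
Reactants: 4 nevadensin (5,7-dihydroxy-6,8,4'-trimethoxyflavone)
Product: 5 5,7-bis(benzyloxy)-6,8-dimethoxy-2-(4-methoxyphenyl)-4H-chromen-4-one
Conditions: BnBr (2.5 equiv), K2CO3, TBAI (cat.), DMF, 70 °C
Reagents that add atoms: benzyl bromide BrCc1ccccc1
Why: Williamson benzylation; the 7-OH reacts first and the chelated 5-OH follows on heating with excess reagent, so both phenols are masked before the oxidation.

Step 4
Reactants: 5 5,7-bis(benzyloxy)-6,8-dimethoxy-2-(4-methoxyphenyl)-4H-chromen-4-one
Product: 7 5,7-bis(benzyloxy)-3-hydroxy-6,8-dimethoxy-2-(4-methoxyphenyl)-4H-chromen-4-one, via flavone 2,3-epoxide 6 (not isolated)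
Conditions: DMDO (acetone solution, excess), CH2Cl2, 0 °C to rt; then p-TsOH·H2O (cat.), CH2Cl2, rt
Reagents that add atoms: dimethyldioxirane CC1(C)OO1
Why: Dioxirane epoxidation of the flavone C2=C3 bond, then acid-catalysed opening to the C2 oxocarbenium and loss of H3 should give the flavonol; the neutral oxidant spares the ethers and the fully substituted A ring.

Step 5
Reactants: 7 5,7-bis(benzyloxy)-3-hydroxy-6,8-dimethoxy-2-(4-methoxyphenyl)-4H-chromen-4-one
Product: 8 5,7-bis(benzyloxy)-3,6,8-trimethoxy-2-(4-methoxyphenyl)-4H-chromen-4-one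
Conditions: MeI, K2CO3, acetone, reflux
Reagents that add atoms: iodomethane CI
Why: Williamson methylation of the only free hydroxyl (the flavonol 3-OH).

Step 6
Reactants: 8 5,7-bis(benzyloxy)-3,6,8-trimethoxy-2-(4-methoxyphenyl)-4H-chromen-4-one
Product: 9 5,7-dihydroxy-3,6,8-trimethoxy-2-(4-methoxyphenyl)-4H-chromen-4-one
Conditions: H2 (1 atm), 10% Pd/C, EtOAc–MeOH, rt
Reagents that add atoms: none
Why: Hydrogenolysis of both benzyl ethers; the tetrasubstituted C2=C3 bond of the vinylogous ester is not reduced under these conditions.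

Step 7
Reactants: 10 propargyl alcohol
Product: 12 (E)-3-iodo-2-methylprop-2-en-1-ol, via alkenylalane 11 (not isolated)
Conditions: AlMe3 (3 equiv), Cp2ZrCl2 (0.25 equiv), CH2Cl2, 0 °C to rt; then I2, THF, −30 to 0 °C; aq. K2CO3 work-up
Reagents that add atoms: trimethylaluminium C[Al](C)C; iodine II
Why: Negishi zirconium-catalysed carboalumination adds Me and Al syn across the alkyne, and iodinolysis of the C–Al bond with retention fixes the E geometry (I trans to CH2OH) that later becomes the E enol ether.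

Step 8
Reactants: 9 5,7-dihydroxy-3,6,8-trimethoxy-2-(4-methoxyphenyl)-4H-chromen-4-one; 12 (E)-3-iodo-2-methylprop-2-en-1-ol
Product: 13 5-hydroxy-7-{[(E)-3-hydroxy-2-methylprop-1-en-1-yl]oxy}-3,6,8-trimethoxy-2-(4-methoxyphenyl)-4H-chromen-4-one
Conditions: CuI (10 mol%), N,N-dimethylglycine·HCl (30 mol%), Cs2CO3 (2 equiv), dioxane, 80 °C
Reagents that add atoms: none
Why: Ullmann-type copper-catalysed O-vinylation of a phenol with a vinyl iodide, which proceeds with retention of alkene geometry; the acidic, unchelated 7-OH should couple in preference to the hydrogen-bonded 5-OH and the aliphatic OH.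

Step 9
Reactants: 13 5-hydroxy-7-{[(E)-3-hydroxy-2-methylprop-1-en-1-yl]oxy}-3,6,8-trimethoxy-2-(4-methoxyphenyl)-4H-chromen-4-one
Product: 14 (E)-3-{[5-hydroxy-3,6,8-trimethoxy-2-(4-methoxyphenyl)-4-oxo-4H-chromen-7-yl]oxy}-2-methylallyl acetate
Conditions: Ac2O (1.1 equiv), Et3N, DMAP (cat.), CH2Cl2, −20 to 0 °C; used crude
Reagents that add atoms: acetic anhydride CC(=O)OC(C)=O
Why: Acylation of the primary allylic alcohol; the chelated, hindered 5-OH should not compete at low temperature with one equivalent of anhydride.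

Step 10
Reactants: 14 (E)-3-{[5-hydroxy-3,6,8-trimethoxy-2-(4-methoxyphenyl)-4-oxo-4H-chromen-7-yl]oxy}-2-methylallyl acetate
Product: 15 5-hydroxy-3,6,8-trimethoxy-2-(4-methoxyphenyl)-7-{[(E)-2-methyl-3-(4,4,5,5-tetramethyl-1,3,2-dioxaborolan-2-yl)prop-1-en-1-yl]oxy}-4H-chromen-4-one
Conditions: Pd2(dba)3 (2.5 mol%), B2pin2 (1.2 equiv), DMSO, 50 °C
Reagents that add atoms: bis(pinacolato)diboron CC1(C)OB(OC1(C)C)B1OC(C)(C)C(C)(C)O1
Why: Miyaura-type palladium-catalysed borylation of an allylic acetate through the aryloxy-substituted π-allyl complex; boron is delivered to the unsubstituted CH2 terminus, and the syn π-allyl formed from the E acetate should keep the E geometry.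

Step 11
Reactants: 15 5-hydroxy-3,6,8-trimethoxy-2-(4-methoxyphenyl)-7-{[(E)-2-methyl-3-(4,4,5,5-tetramethyl-1,3,2-dioxaborolan-2-yl)prop-1-en-1-yl]oxy}-4H-chromen-4-one; 3 7-methoxy-2-oxo-2H-chromene-8-carbaldehyde
Product: 17 5-hydroxy-7-{[(1R,2S)-1-hydroxy-1-(7-methoxy-2-oxo-2H-chromen-8-yl)-3-methylbut-3-en-2-yl]oxy}-3,6,8-trimethoxy-2-(4-methoxyphenyl)-4H-chromen-4-one (target CNP0117808.1), via pinacol borate ester 16 (not isolated)
Conditions: (S)-TRIP (10 mol%), 4 Å MS, toluene–CH2Cl2, −30 to 0 °C; aq. NaHCO3 work-up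
Reagents that add atoms: none
Why: Asymmetric allylboration under chiral phosphoric acid catalysis: the aldehyde oxygen binds boron and the allyl unit is transferred through a closed six-membered chair transition state, with the catalyst P–OH hydrogen-bonded to the pseudoaxial boronate oxygen and P=O to the formyl C–H; the closest known reaction types are the TRIP-catalysed crotylboration of aryl aldehydes and the addition of (E)-γ-alkoxyallylboronates to aldehydes. No ring is closed; the new bond is C1'–C2', made by the oxygen-bearing γ-carbon of the enol ether with allylic transposition, which unveils the isopropenyl group. The configuration of C2' relative to C1' (anti) is controlled by the E geometry fixed in steps 7–10, because the coumarinyl group and the γ-aryloxy group both sit equatorial in the chair. C1' (R) is controlled by the catalyst: (R)-TRIP is taken, from recalled precedent with aryl aldehydes, to direct allyl transfer to the Re face, so (S)-TRIP is chosen for the Si face needed here; if that sense is reversed for this aldehyde, the antipodal catalyst is used. The step needs chemoselectivity for the formyl group, secured because the chelated flavone C4=O and the coumarin lactone are inert to allylboronates, and it needs the catalysed path to outrun the racemic background, secured by low temperature and the low intrinsic reactivity of pinacol esters.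

**Compound list**

1 | umbelliferone (7-hydroxycoumarin) | O=c1ccc2ccc(O)cc2o1 | starting material
2 | 7-hydroxy-2-oxo-2H-chromene-8-carbaldehyde | O=Cc1c(O)ccc2ccc(=O)oc12 | intermediate
3 | 7-methoxy-2-oxo-2H-chromene-8-carbaldehyde | COc1ccc2ccc(=O)oc2c1C=O | intermediate
4 | nevadensin (5,7-dihydroxy-6,8-dimethoxy-2-(4-methoxyphenyl)-4H-chromen-4-one) | COc1ccc(cc1)-c1cc(=O)c2c(O)c(OC)c(O)c(OC)c2o1 | starting material
5 | 5,7-bis(benzyloxy)-6,8-dimethoxy-2-(4-methoxyphenyl)-4H-chromen-4-one | COc1ccc(cc1)-c1cc(=O)c2c(OCc3ccccc3)c(OC)c(OCc3ccccc3)c(OC)c2o1 | intermediate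
6 | flavone 2,3-epoxide of 5 (racemic, not isolated) | COc1ccc(cc1)C23OC2C(=O)c2c(OCc4ccccc4)c(OC)c(OCc4ccccc4)c(OC)c2O3 | intermediate
7 | 5,7-bis(benzyloxy)-3-hydroxy-6,8-dimethoxy-2-(4-methoxyphenyl)-4H-chromen-4-one | COc1ccc(cc1)-c1oc2c(OC)c(OCc3ccccc3)c(OC)c(OCc3ccccc3)c2c(=O)c1O | intermediate
8 | 5,7-bis(benzyloxy)-3,6,8-trimethoxy-2-(4-methoxyphenyl)-4H-chromen-4-one | COc1ccc(cc1)-c1oc2c(OC)c(OCc3ccccc3)c(OC)c(OCc3ccccc3)c2c(=O)c1OC | intermediate
9 | 5,7-dihydroxy-3,6,8-trimethoxy-2-(4-methoxyphenyl)-4H-chromen-4-one | COc1ccc(cc1)-c1oc2c(OC)c(O)c(OC)c(O)c2c(=O)c1OC | intermediate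
10 | propargyl alcohol | C#CCO | starting material
11 | (E)-alkenylalane, dimethylaluminium alkoxide of (E)-3-(dimethylalumanyl)-2-methylprop-2-en-1-ol (not isolated) | C[Al](C)/C=C(C)/CO[Al](C)C | intermediate
12 | (E)-3-iodo-2-methylprop-2-en-1-ol | OC/C(C)=C/I | intermediate
13 | 5-hydroxy-7-{[(E)-3-hydroxy-2-methylprop-1-en-1-yl]oxy}-3,6,8-trimethoxy-2-(4-methoxyphenyl)-4H-chromen-4-one | COc1ccc(cc1)-c1oc2c(OC)c(O/C=C(C)/CO)c(OC)c(O)c2c(=O)c1OC | intermediate
14 | (E)-3-{[5-hydroxy-3,6,8-trimethoxy-2-(4-methoxyphenyl)-4-oxo-4H-chromen-7-yl]oxy}-2-methylallyl acetate | COc1ccc(cc1)-c1oc2c(OC)c(O/C=C(C)/COC(C)=O)c(OC)c(O)c2c(=O)c1OC | intermediate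
15 | 5-hydroxy-3,6,8-trimethoxy-2-(4-methoxyphenyl)-7-{[(E)-2-methyl-3-(4,4,5,5-tetramethyl-1,3,2-dioxaborolan-2-yl)prop-1-en-1-yl]oxy}-4H-chromen-4-one | COc1ccc(cc1)-c1oc2c(OC)c(O/C=C(C)/CB3OC(C)(C)C(C)(C)O3)c(OC)c(O)c2c(=O)c1OC | intermediate
16 | pinacol borate ester of the target at the C1' oxygen (not isolated) | C=C(C)[C@H](Oc1c(OC)c(O)c2c(=O)c(OC)c(-c3ccc(OC)cc3)oc2c1OC)[C@H](OB1OC(C)(C)C(C)(C)O1)c1c(OC)ccc2ccc(=O)oc12 | intermediate
17 | 5-hydroxy-7-{[(1R,2S)-1-hydroxy-1-(7-methoxy-2-oxo-2H-chromen-8-yl)-3-methylbut-3-en-2-yl]oxy}-3,6,8-trimethoxy-2-(4-methoxyphenyl)-4H-chromen-4-one (CNP0117808.1) | C=C(C)[C@H](Oc1c(OC)c(O)c2c(=O)c(OC)c(-c3ccc(OC)cc3)oc2c1OC)[C@H](O)c1c(OC)ccc2ccc(=O)oc12 | target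

**Totals**

Total step count: 11. Longest linear sequence: 8 steps (steps 3, 4, 5, 6, 8, 9, 10, 11, from nevadensin 4 to the target 17).

**Steps most likely to fail**

1. Step 11 (key step). The addition to the di-ortho-oxygenated, electron-rich aldehyde may be slow, the catalyst may give incomplete facial control, and the acid may degrade the enol ether boronate before it reacts. Fallback by an enamine aldol that makes the same C1'–C2' bond: setting out from 9, alkylation of the 7-OH with chloroacetone (K2CO3, acetone, 50 °C) should give 5-hydroxy-3,6,8-trimethoxy-2-(4-methoxyphenyl)-7-(2-oxopropoxy)-4H-chromen-4-one F1. A D-proline-catalysed direct aldol of this ketone with aldehyde 3 (DMSO, rt) should occur at the oxygen-bearing α-carbon and give the anti (3R,4R)-3-aryloxy-4-hydroxy-4-(7-methoxy-2-oxo-2H-chromen-8-yl)butan-2-one F2. Lombardo methylenation of the methyl ketone (Zn, CH2Br2, TiCl4, THF–CH2Cl2, 0 °C), which is non-basic and tolerates free hydroxyls, comes back to the route at 17.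

2. Step 10. The aryloxy-π-allyl palladium intermediate may lose its geometry by π–σ–π isomerisation (which would later appear as the syn diastereomer), or boron may be delivered to the wrong terminus. Fallback that never passes through a π-allyl: setting out from 9, the same copper-catalysed O-vinylation with (E)-2-bromo-1-iodoprop-1-ene (from propyne and IBr), selective at the C–I bond, should give 7-{[(E)-2-bromoprop-1-en-1-yl]oxy}-5-hydroxy-3,6,8-trimethoxy-2-(4-methoxyphenyl)-4H-chromen-4-one F3. A stereoretentive sp2–sp3 Suzuki coupling of this vinyl bromide with bis(pinacolato)borylmethane (Pd[P(t-Bu)3]2, aq. KOH, dioxane, rt) comes back to the route at 15.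

3. Step 8. Coupling may be sluggish at the hindered 7-phenoxide flanked by two methoxy groups, the 5-hydroxy-4-keto unit may sequester copper, and the 5-OH or the aliphatic OH may compete. Fallback by addition–elimination instead of copper catalysis: setting out from 9, reaction of the 7-phenoxide with (E)-3-bromo-2-methylacrylaldehyde (K2CO3, DMF, 0 °C to rt) should give (E)-3-{[5-hydroxy-3,6,8-trimethoxy-2-(4-methoxyphenyl)-4-oxo-4H-chromen-7-yl]oxy}-2-methylacrylaldehyde F4, the E isomer being the thermodynamic push–pull alkene. Luche 1,2-reduction (NaBH4, CeCl3·7H2O, MeOH, −40 °C) comes back to the route at 13.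

**Further compounds**

F1 | step 11 | 5-hydroxy-3,6,8-trimethoxy-2-(4-methoxyphenyl)-7-(2-oxopropoxy)-4H-chromen-4-one | COc1ccc(cc1)-c1oc2c(OC)c(OCC(C)=O)c(OC)c(O)c2c(=O)c1OC
F2 | step 11 | (3R,4R)-4-hydroxy-3-{[5-hydroxy-3,6,8-trimethoxy-2-(4-methoxyphenyl)-4-oxo-4H-chromen-7-yl]oxy}-4-(7-methoxy-2-oxo-2H-chromen-8-yl)butan-2-one | CC(=O)[C@H](Oc1c(OC)c(O)c2c(=O)c(OC)c(-c3ccc(OC)cc3)oc2c1OC)[C@H](O)c1c(OC)ccc2ccc(=O)oc12
F3 | step 10 | 7-{[(E)-2-bromoprop-1-en-1-yl]oxy}-5-hydroxy-3,6,8-trimethoxy-2-(4-methoxyphenyl)-4H-chromen-4-one | COc1ccc(cc1)-c1oc2c(OC)c(O/C=C(C)/Br)c(OC)c(O)c2c(=O)c1OC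
F4 | step 8 | (E)-3-{[5-hydroxy-3,6,8-trimethoxy-2-(4-methoxyphenyl)-4-oxo-4H-chromen-7-yl]oxy}-2-methylacrylaldehyde | COc1ccc(cc1)-c1oc2c(OC)c(O/C=C(C)/C=O)c(OC)c(O)c2c(=O)c1OC
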